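The naphthalene is traced back to a tetralin whose ring A (C1–C4, C4a, C8a) is closed by making only the C2–C3 bond. C1 carries both the fused ring B and the pendant ring C. A radical arriving at C2 of a C1=C2 alkene therefore leaves a doubly benzylic radical at C1. C3, the future naphthol carbon, enters as an aldehyde whose polarity is inverted by SmI2. One operation thus builds ring A with its C3 oxygen in place. The precursor is a ring B arylacetaldehyde bearing an ortho 1-aryl-3-arylprop-1-enyl group, assembled under non-acidic conditions. Oxidation, dehydrogenation and hydrogenolysis finish the synthesis.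

Key step: step 13

Remark on numbering: locants C1–C8a are those of the target naphthalene and are kept for all precursors. Ring B is C4a–C8a, ring C is the aryl group at C1, and ring D is the catechol ring of the C2 benzyl group.

Assumption: alkenes 15, 16, 18 and 19 are taken to form as E/Z mixtures, and 22 and 23 as racemic diastereomer mixtures. One isomer is drawn and the mixtures are carried on, since all converge at 24.

Remark on design: C3 stays at the alcohol level until the step before the cyclisation and is unveiled by a buffered oxidation. An acid-generated oxocarbenium ion at C3 would be captured by the electron-rich C1=C2 bond, and the adduct would aromatise with loss of the C3 oxygen.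

Step 1
Reactants: 1 syringaldehyde (4-hydroxy-3,5-dimethoxybenzaldehyde)
Product: 2 4-(benzyloxy)-3,5-dimethoxybenzaldehyde
Conditions: BnBr, K2CO3, DMF, rt
Reagents that add atoms: benzyl bromide, BrCc1ccccc1
Why: Williamson ether synthesis on an acidic para-formyl phenol; benzyl is chosen so that all four phenol masks fall together in the last step.

Step 2
Reactants: 2 4-(benzyloxy)-3,5-dimethoxybenzaldehyde
Product: 3 4-(benzyloxy)-2-bromo-3,5-dimethoxybenzaldehyde
Conditions: NBS (1.05 equiv), MeCN, rt, dark
Reagents that add atoms: N-bromosuccinimide, O=C1CCC(=O)N1Br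
Why: Electrophilic aromatic bromination under ionic conditions; the two free ring B positions are equivalent and lie ortho and para to methoxy groups, as in the familiar bromination of 3,4,5-trimethoxybenzaldehyde, while the unactivated benzyl phenyl ring is not attacked.

Step 3
Reactants: 4 4-bromo-3-methoxyphenol
Product: 5 4-(benzyloxy)-1-bromo-2-methoxybenzene
Conditions: BnBr, K2CO3, DMF, rt
Reagents that add atoms: benzyl bromide, BrCc1ccccc1
Why: Williamson ether synthesis; the aryl bromide is inert to carbonate and benzyl bromide.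

Step 4
Reactants: 5 4-(benzyloxy)-1-bromo-2-methoxybenzene; 3 4-(benzyloxy)-2-bromo-3,5-dimethoxybenzaldehyde
Product: 7 racemic [4-(benzyloxy)-2-bromo-3,5-dimethoxyphenyl][4-(benzyloxy)-2-methoxyphenyl]methanol, via aryllithium 6 (not isolated)
Conditions: 5, n-BuLi, THF, −78 °C; then 3, −78 °C; aq NH4Cl
Reagents that add atoms: none
Why: Bromine–lithium exchange followed by 1,2-addition; exchange on 5 is complete before 3 is added, carbonyl addition outruns exchange with the bromide of 3 at −78 °C, and the racemic carbinol centre is removed in the next step.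

Step 5
Reactants: 7 racemic diaryl carbinol
Product: 8 [4-(benzyloxy)-2-bromo-3,5-dimethoxyphenyl][4-(benzyloxy)-2-methoxyphenyl]methanone
Conditions: Dess–Martin periodinane, CH2Cl2, 0 °C to rt
Reagents that add atoms: none
Why: Dess–Martin oxidation converts hindered benzhydrols into benzophenones under mild conditions that leave benzyl ethers and the aryl bromide alone.

Step 6
Reactants: 9 hydroxytyrosol (2-(3,4-dihydroxyphenyl)ethanol)
Product: 10 2-[3,4-bis(benzyloxy)phenyl]ethanol
Conditions: BnBr (2.2 equiv), K2CO3, acetone, reflux, N2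
Reagents that add atoms: benzyl bromide, BrCc1ccccc1
Why: Chemoselective Williamson ether synthesis; carbonate deprotonates only the two phenols, so the primary alcohol stays free, and this starting material already holds the two-carbon arm of ring D.

Step 7
Reactants: 10 2-[3,4-bis(benzyloxy)phenyl]ethanol
Product: 11 1,2-bis(benzyloxy)-4-(2-bromoethyl)benzene
Conditions: CBr4, PPh3, CH2Cl2, 0 °C
Reagents that add atoms: carbon tetrabromide, BrC(Br)(Br)Br
Why: The Appel reaction turns the primary alcohol into the bromide by SN2 displacement of the oxyphosphonium group under neutral conditions.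

Step 8
Reactants: 11 1,2-bis(benzyloxy)-4-(2-bromoethyl)benzene; 8 bromobenzophenone
Product: 13 racemic 1-[4-(benzyloxy)-2-bromo-3,5-dimethoxyphenyl]-1-[4-(benzyloxy)-2-methoxyphenyl]-3-[3,4-bis(benzyloxy)phenyl]propan-1-ol, via Grignard reagent 12 (not isolated)
Conditions: 11, Mg, THF, rt to 40 °C; then 8, LaCl3·2LiCl, THF, 0 °C to rt; aq NH4Cl
Reagents that add atoms: none
Why: Grignard addition to a non-enolisable diaryl ketone; the lanthanum salt activates the carbonyl and suppresses β-hydride reduction, an alkyl Grignard reagent does not exchange with the electron-rich aryl bromide at this temperature, and the racemic carbinol centre disappears in the next step.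

Step 9
Reactants: 13 racemic tertiary alcohol
Product: 15 1-[4-(benzyloxy)-2-bromo-3,5-dimethoxyphenyl]-1-[4-(benzyloxy)-2-methoxyphenyl]-3-[3,4-bis(benzyloxy)phenyl]prop-1-ene (E/Z mixture; the isomer drawn has ring C cis to the C2 methylene), via tertiary mesylate 14 (not isolated)
Conditions: MsCl, Et3N (excess), CH2Cl2, 0 °C to rt
Reagents that add atoms: none
Why: Dehydration by mesylation and E1-type elimination in basic medium; only the future C2 carries β-hydrogens, so one constitutional alkene results, and the amine prevents reprotonation to the diaryl cation, which could otherwise alkylate ring D to an indane.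

Step 10
Reactants: 15 bromo triarylpropene
Product: 16 1-[4-(benzyloxy)-2-ethenyl-3,5-dimethoxyphenyl]-1-[4-(benzyloxy)-2-methoxyphenyl]-3-[3,4-bis(benzyloxy)phenyl]prop-1-ene (E/Z mixture; same isomer drawn)
Conditions: vinylboronic acid pinacol ester, Pd(OAc)2 (5 mol%), SPhos (10 mol%), K3PO4, toluene/H2O, 90 °C
Reagents that add atoms: vinylboronic acid pinacol ester, C=CB1OC(C)(C)C(C)(C)O1
Why: Suzuki–Miyaura coupling; the bulky electron-rich biaryl phosphine lets zerovalent palladium insert into the doubly ortho-substituted bromide, the small vinyl partner transmetalates quickly, and phosphate is too weak a base to shift the C1=C2 bond.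

Step 11
Reactants: 16 vinyl triarylpropene
Product: 18 2-{3-(benzyloxy)-2,4-dimethoxy-6-[1-(4-benzyloxy-2-methoxyphenyl)-3-(3,4-dibenzyloxyphenyl)prop-1-en-1-yl]phenyl}ethanol (E/Z mixture; same isomer drawn), via B-alkyl-9-BBN adduct 17 (not isolated)
Conditions: 9-BBN, THF, 0 °C to rt; then H2O2, aq NaOH, 0 °C
Reagents that add atoms: hydrogen peroxide, OO
Why: Brown hydroboration–oxidation; 9-BBN places boron on the terminal carbon of the monosubstituted styrene and ignores the hindered trisubstituted C1=C2 bond, so C3 and C4 are installed without acid.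

Step 12
Reactants: 18 primary alcohol
Product: 19 2-{3-(benzyloxy)-2,4-dimethoxy-6-[1-(4-benzyloxy-2-methoxyphenyl)-3-(3,4-dibenzyloxyphenyl)prop-1-en-1-yl]phenyl}acetaldehyde (E/Z mixture; same isomer drawn)
Conditions: Dess–Martin periodinane, NaHCO3, CH2Cl2, 0 °C; used at once
Reagents that add atoms: none
Why: Buffered Dess–Martin oxidation stops at the arylacetaldehyde and avoids both the acid that would start a Prins closure and the strong base that would enolise the product.

Step 13
Reactants: 19 arylacetaldehyde
Product: 22 racemic 6-(benzyloxy)-1-[4-(benzyloxy)-2-methoxyphenyl]-2-[3,4-bis(benzyloxy)benzyl]-5,7-dimethoxy-1,2,3,4-tetrahydronaphthalen-3-ol (diastereomer mixture; the all-trans (1S*,2S*,3S*) isomer is drawn), via samarium ketyl 20 (not isolated), via C1 diarylmethyl radical 21 (not isolated)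
Conditions: SmI2 (0.1 M in THF, 3 equiv), HMPA (12 equiv), t-BuOH (3 equiv), THF, 0 °C; 19 added slowly (final about 5 mM)
Reagents that add atoms: none
Why: HMPA-activated divalent samarium transfers one electron to the aldehyde, the nucleophilic ketyl carbon C3 of 20 adds to C2 of the C1=C2 bond to give radical 21, and a second SmI2 reduces this radical before t-BuOH delivers the proton to C1; the closest known reaction type is the samarium diiodide ketyl–olefin reductive cyclisation onto styrene-type acceptors. Ring A closes in the 6-endo-trig mode, with both alkene carbons ending inside the new six-membered ring. The selectivity needed is 6-endo over 5-exo, and the substrate secures it: attack at C2 meets a CH carbon and leaves a radical at C1 stabilised by rings B and C, whereas 5-exo attack would have to hit the fully substituted, twisted C1 and would leave a plain secondary alkyl radical, in line with the endo preference of 5-substituted 5-hexenyl radicals. C3 and C2 are set together in a half-chair transition state in which the bulky HMPA-solvated O–Sm group and the C2 benzyl arm should both sit pseudo-equatorial (2,3-trans), and C1 is set by the face from which the reduced benzylic centre takes up its proton under the influence of the C2 substituent. None of these centres needs control, because C1, C2 and C3 all become sp2 in step 15 and both alkene isomers funnel into the same planar C1 radical. Slow addition at high dilution disfavours pinacol coupling, t-BuOH is too weak a donor to quench the ketyl before it cyclises, and aryl benzyl ethers and the electron-rich diarylalkene are not reduced by SmI2–HMPA.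

Step 14
Reactants: 22 tetralin-3-ol (diastereomer mixture)
Product: 23 racemic 6-(benzyloxy)-1-[4-(benzyloxy)-2-methoxyphenyl]-2-[3,4-bis(benzyloxy)benzyl]-5,7-dimethoxy-1,2-dihydronaphthalen-3(4H)-one (2-tetralone type; the 1,2-trans (1S*,2S*) isomer is drawn)
Conditions: Dess–Martin periodinane, NaHCO3, CH2Cl2, 0 °C to rt; used without storage
Reagents that add atoms: none
Why: Dess–Martin oxidation of the secondary alcohol removes the C3 stereocentre under buffered, non-enolising conditions suited to an air-sensitive 2-tetralone.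

Step 15
Reactants: 23 tetralone
Product: 24 6-(benzyloxy)-1-[4-(benzyloxy)-2-methoxyphenyl]-2-[3,4-bis(benzyloxy)benzyl]-5,7-dimethoxynaphthalen-3-ol
Conditions: DDQ (1.05 equiv), 1,4-dioxane, rt, Ar
Reagents that add atoms: none
Why: DDQ dehydrogenation; the ketone reacts through its ring-B-conjugated C3=C4 enol, a 1,2-dihydronaphthalene that gives up the doubly benzylic C1 hydride and then the C2 proton, so ring A aromatises and the last stereocentres vanish, while one equivalent at room temperature spares the aryl benzyl ethers.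

Step 16
Reactants: 24 tetrabenzyl naphthol
Product: 25 2-(3,4-dihydroxybenzyl)-1-(4-hydroxy-2-methoxyphenyl)-5,7-dimethoxynaphthalene-3,6-diol (CNP0000244.0)
Conditions: H2 (1 atm), Pd/C (10 wt% Pd), THF/MeOH, rt; work-up under Ar
Reagents that add atoms: none
Why: Catalytic hydrogenolysis cleaves the four O-benzyl bonds in one operation, while the aryl methyl ethers, the C2 benzyl C–C bonds and the naphthalene core are inert at atmospheric pressure.

Compound list
1 | syringaldehyde | COc1cc(C=O)cc(OC)c1O | starting material
2 | 4-(benzyloxy)-3,5-dimethoxybenzaldehyde | COc1cc(C=O)cc(OC)c1OCc1ccccc1 | intermediate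
3 | 4-(benzyloxy)-2-bromo-3,5-dimethoxybenzaldehyde | O=Cc1cc(OC)c(OCc2ccccc2)c(OC)c1Br | intermediate
4 | 4-bromo-3-methoxyphenol | COc1cc(O)ccc1Br | starting material
5 | 4-(benzyloxy)-1-bromo-2-methoxybenzene | COc1cc(OCc2ccccc2)ccc1Br | intermediate
6 | [4-(benzyloxy)-2-methoxyphenyl]lithium (not isolated) | [Li]c1ccc(OCc2ccccc2)cc1OC | intermediate
7 | racemic diaryl carbinol | OC(c1cc(OC)c(OCc2ccccc2)c(OC)c1Br)c1ccc(OCc2ccccc2)cc1OC | intermediate
8 | bromobenzophenone of rings B and C | O=C(c1cc(OC)c(OCc2ccccc2)c(OC)c1Br)c1ccc(OCc2ccccc2)cc1OC | intermediate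
9 | hydroxytyrosol | OCCc1ccc(O)c(O)c1 | starting material
10 | 2-[3,4-bis(benzyloxy)phenyl]ethanol | OCCc1ccc(OCc2ccccc2)c(OCc2ccccc2)c1 | intermediate
11 | 1,2-bis(benzyloxy)-4-(2-bromoethyl)benzene | BrCCc1ccc(OCc2ccccc2)c(OCc2ccccc2)c1 | intermediate
12 | 2-[3,4-bis(benzyloxy)phenyl]ethylmagnesium bromide (not isolated) | Br[Mg]CCc1ccc(OCc2ccccc2)c(OCc2ccccc2)c1 | intermediate
13 | racemic 1,1,3-triarylpropan-1-ol | OC(CCc1ccc(OCc2ccccc2)c(OCc2ccccc2)c1)(c1cc(OC)c(OCc2ccccc2)c(OC)c1Br)c1ccc(OCc2ccccc2)cc1OC | intermediate
14 | methanesulfonate of 13 (not isolated) | CS(=O)(=O)OC(CCc1ccc(OCc2ccccc2)c(OCc2ccccc2)c1)(c1cc(OC)c(OCc2ccccc2)c(OC)c1Br)c1ccc(OCc2ccccc2)cc1OC | intermediate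
15 | bromo triarylpropene (ring C cis to CH2 drawn) | Brc1c(OC)c(OCc2ccccc2)c(OC)cc1/C(c1ccc(OCc2ccccc2)cc1OC)=C/Cc1ccc(OCc2ccccc2)c(OCc2ccccc2)c1 | intermediate
16 | vinyl triarylpropene (same isomer drawn) | C=Cc1c(OC)c(OCc2ccccc2)c(OC)cc1/C(c1ccc(OCc2ccccc2)cc1OC)=C/Cc1ccc(OCc2ccccc2)c(OCc2ccccc2)c1 | intermediate
17 | B-(2-arylethyl)-9-borabicyclo[3.3.1]nonane adduct of 16 (not isolated) | C(Cc1c(OC)c(OCc2ccccc2)c(OC)cc1/C(c1ccc(OCc2ccccc2)cc1OC)=C/Cc1ccc(OCc2ccccc2)c(OCc2ccccc2)c1)B1C2CCCC1CCC2 | intermediate
18 | 2-arylethanol with ortho triarylpropenyl group (same isomer drawn) | OCCc1c(OC)c(OCc2ccccc2)c(OC)cc1/C(c1ccc(OCc2ccccc2)cc1OC)=C/Cc1ccc(OCc2ccccc2)c(OCc2ccccc2)c1 | intermediate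
19 | arylacetaldehyde, precursor of the key step (same isomer drawn) | O=CCc1c(OC)c(OCc2ccccc2)c(OC)cc1/C(c1ccc(OCc2ccccc2)cc1OC)=C/Cc1ccc(OCc2ccccc2)c(OCc2ccccc2)c1 | intermediate
20 | O-samarium ketyl radical at C3 (not isolated) | I[Sm](I)O[CH]Cc1c(OC)c(OCc2ccccc2)c(OC)cc1/C(c1ccc(OCc2ccccc2)cc1OC)=C/Cc1ccc(OCc2ccccc2)c(OCc2ccccc2)c1 | intermediate
21 | cyclised C1 diarylmethyl radical, 2,3-trans drawn (not isolated) | I[Sm](I)O[C@H]1Cc2c(OC)c(OCc3ccccc3)c(OC)cc2[C](c2ccc(OCc3ccccc3)cc2OC)[C@@H]1Cc1ccc(OCc2ccccc2)c(OCc2ccccc2)c1 | intermediate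
22 | racemic 1-aryl-2-benzyltetralin-3-ol, all-trans (1S*,2S*,3S*) drawn | O[C@H]1Cc2c(OC)c(OCc3ccccc3)c(OC)cc2[C@@H](c2ccc(OCc3ccccc3)cc2OC)[C@@H]1Cc1ccc(OCc2ccccc2)c(OCc2ccccc2)c1 | intermediate
23 | racemic 1-aryl-2-benzyl-2-tetralone-type ketone (C3=O), 1,2-trans drawn | O=C1Cc2c(OC)c(OCc3ccccc3)c(OC)cc2[C@@H](c2ccc(OCc3ccccc3)cc2OC)[C@@H]1Cc1ccc(OCc2ccccc2)c(OCc2ccccc2)c1 | intermediate
24 | tetrabenzyl naphthalen-3-ol | Oc1cc2c(OC)c(OCc3ccccc3)c(OC)cc2c(-c2ccc(OCc3ccccc3)cc2OC)c1Cc1ccc(OCc2ccccc2)c(OCc2ccccc2)c1 | intermediate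
25 | CNP0000244.0 | COc1cc(O)ccc1-c1c(Cc2ccc(O)c(O)c2)c(O)cc2c(OC)c(O)c(OC)cc12 | target

Total step count: 16.
Longest linear sequence: 13 steps, from syringaldehyde 1 through steps 1, 2, 4, 5 and 8–16.

Steps most likely to fail

Step 13. The addition of the nucleophilic ketyl to an electron-rich, trisubstituted alkene may be slow. Simple reduction of the aldehyde or pinacol dimerisation could then overtake ring closure. The fallback closes the same C2–C3 bond by polar rather than radical chemistry and sets out from 19. Me2AlCl in CH2Cl2 at −78 °C should trigger a Prins-type carbonyl–ene cyclisation. The nucleophilic C2 attacks the complexed aldehyde and the C1 diaryl cation loses the C2 proton. This gives the racemic allylic alcohol 1-aryl-2-benzyl-3,4-dihydronaphthalen-3-ol F1, held as its aluminium alkoxide until a cold quench. Buffered Dess–Martin oxidation then gives the 1-aryl-2-benzylnaphthalen-3(4H)-one F2, which tautomerises at once. The route is rejoined at 24.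

Step 15. After aromatisation, the free electron-rich naphthol and the C2 methylene flanked by two oxygenated arenes may undergo further hydride abstraction by DDQ. The fallback masks the oxygen before dehydrogenation and sets out from 23. Ac2O, Et3N and DMAP should give the ring-B-conjugated enol acetate F3, a 1,2-dihydronaphthalene. DDQ or chloranil aromatises it to the less oxidisable naphthyl acetate F4. K2CO3 in MeOH then removes the acetyl group, and the route is rejoined at 24.

Step 8. β-Hydride transfer from the primary Grignard reagent may reduce the hindered ketone, or steric shielding by the two ortho substituents may stop the addition. The fallback reverses the order of the two carbon–carbon bond formations and sets out from 3. Grignard reagent 12 is added to the unhindered aldehyde 3 to give the racemic secondary alcohol 1-(2-bromoaryl)-3-arylpropan-1-ol F5. Dess–Martin oxidation gives the aryl 2-arylethyl ketone F6. Aryllithium 6, which has no β-hydrogen to transfer, is then added at −78 °C. The route is rejoined at 13.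

Further compounds
F1 | step 13 | racemic 6-(benzyloxy)-1-[4-(benzyloxy)-2-methoxyphenyl]-2-[3,4-bis(benzyloxy)benzyl]-5,7-dimethoxy-3,4-dihydronaphthalen-3-ol | OC1Cc2c(OC)c(OCc3ccccc3)c(OC)cc2C(c2ccc(OCc3ccccc3)cc2OC)=C1Cc1ccc(OCc2ccccc2)c(OCc2ccccc2)c1
F2 | step 13 | 6-(benzyloxy)-1-[4-(benzyloxy)-2-methoxyphenyl]-2-[3,4-bis(benzyloxy)benzyl]-5,7-dimethoxynaphthalen-3(4H)-one | O=C1Cc2c(OC)c(OCc3ccccc3)c(OC)cc2C(c2ccc(OCc3ccccc3)cc2OC)=C1Cc1ccc(OCc2ccccc2)c(OCc2ccccc2)c1
F3 | step 15 | racemic enol acetate of 23 (C3=C4, 1,2-trans drawn) | CC(=O)OC1=Cc2c(OC)c(OCc3ccccc3)c(OC)cc2[C@@H](c2ccc(OCc3ccccc3)cc2OC)[C@@H]1Cc1ccc(OCc2ccccc2)c(OCc2ccccc2)c1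
F4 | step 15 | acetate of naphthol 24 | CC(=O)Oc1cc2c(OC)c(OCc3ccccc3)c(OC)cc2c(-c2ccc(OCc3ccccc3)cc2OC)c1Cc1ccc(OCc2ccccc2)c(OCc2ccccc2)c1
F5 | step 8 | racemic 1-[4-(benzyloxy)-2-bromo-3,5-dimethoxyphenyl]-3-[3,4-bis(benzyloxy)phenyl]propan-1-ol | OC(CCc1ccc(OCc2ccccc2)c(OCc2ccccc2)c1)c1cc(OC)c(OCc2ccccc2)c(OC)c1Br
F6 | step 8 | 1-[4-(benzyloxy)-2-bromo-3,5-dimethoxyphenyl]-3-[3,4-bis(benzyloxy)phenyl]propan-1-one | O=C(CCc1ccc(OCc2ccccc2)c(OCc2ccccc2)c1)c1cc(OC)c(OCc2ccccc2)c(OC)c1Br
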